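Glabrol is disconnected at the C2–C3 bond of ring C. The key step exploits the β-aryloxy ketone unit O1–C2–C3–C4(=O), in which C2 is benzylic to the para-oxygenated ring B. In a racemic 2-aryl-4-methylene-4H-1,3-benzodioxine, C2 is the acetal carbon flanked by O1 and the enol oxygen, and C3 is the terminal =CH2 carbon on C4. A chiral silylium ion pair opens this acetal and returns the enol carbon to C2. One operation thus forms C2–C3, closes ring C and sets the only stereocentre, with both acetal enantiomers converging. The precursor is assembled from a salicylic acid and an aldehyde, and one double cross-metathesis completes both prenyl groups.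

Key step: step 10

Remark on the chemistry: the sense of induction of the ion pair cannot be predicted; the catalyst enantiomer that furnishes the (S)-flavanone, as judged from the first run, is the one used.
Remark on the chemistry: the target SMILES encodes (2S), the natural configuration. Prenyl means 3-methylbut-2-en-1-yl.
Remark on the design: allyl groups are carried through the Lewis acid-mediated acetal formation and turned into the acid-sensitive prenyl groups afterwards. The catalyst carries the same silyl group (TBS) as the two phenol protecting groups, so silyl exchange is degenerate.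
Remark on stoichiometry: step 1 consumes two molecules of allyl bromide and step 8 two molecules of 2-methyl-2-butene; in each case the second molecule is entered under "Reagents that add atoms".

Step 1
Reactants: 1 2,4-dihydroxybenzoic acid; 2 allyl bromide
Product: 3 allyl 4-(allyloxy)-2-hydroxybenzoate
Conditions: allyl bromide (2.1 equiv), K2CO3 (2.2 equiv), DMF, rt
Reagents that add atoms: allyl bromide (a second equivalent of 2, for the 4-O-allyl group), C=CCBr
Why: Double Williamson-type O-alkylation in which one molecule of allyl bromide esterifies the carboxylate and a second one alkylates the 4-phenoxide, while the 2-OH stays locked in its hydrogen bond to the carbonyl group and should not be alkylated.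

Step 2
Reactants: 3 allyl 4-(allyloxy)-2-hydroxybenzoate
Product: 4 allyl 3-allyl-2,4-dihydroxybenzoate
Conditions: PhNEt2, 200 °C, argon
Reagents that add atoms: none
Why: Aromatic Claisen rearrangement; the [3,3] shift should go to C3 and not C5 because the hydrogen-bonded salicylate chelate gives the C3–C4 bond the higher double-bond character.

Step 3
Reactants: 4 allyl 3-allyl-2,4-dihydroxybenzoate
Product: 5 allyl 3-allyl-4-(tert-butyldimethylsilyloxy)-2-hydroxybenzoate
Conditions: TBSCl (1.1 equiv), imidazole, DMF, 0 °C to rt
Reagents that add atoms: tert-butyldimethylsilyl chloride, CC(C)(C)[Si](C)(C)Cl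
Why: Imidazole-promoted silylation of a phenol; only the free 4-OH reacts, since the chelated and doubly flanked 2-OH is inert to one equivalent of silyl chloride.

Step 4
Reactants: 5 allyl 3-allyl-4-(tert-butyldimethylsilyloxy)-2-hydroxybenzoate
Product: 6 3-allyl-4-(tert-butyldimethylsilyloxy)-2-hydroxybenzoic acid
Conditions: Pd(PPh3)4 (3 mol %), morpholine (3 equiv), THF, rt; cold aqueous citric acid work-up
Reagents that add atoms: none
Why: Tsuji–Trost deallylation; zerovalent palladium ionises only the allyl ester and morpholine traps the π-allyl complex, so the aryl silyl ether and the C-allyl group should stay intact under these neutral conditions.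

Step 5
Reactants: 7 4-(allyloxy)benzaldehyde
Product: 8 3-allyl-4-hydroxybenzaldehyde
Conditions: neat, 200 °C, argon
Reagents that add atoms: none
Why: Aromatic Claisen rearrangement; both ortho positions are equivalent, so a single C-allyl phenol is expected.

Step 6
Reactants: 8 3-allyl-4-hydroxybenzaldehyde
Product: 9 3-allyl-4-(tert-butyldimethylsilyloxy)benzaldehyde
Conditions: TBSCl, imidazole, CH2Cl2, rt
Reagents that add atoms: tert-butyldimethylsilyl chloride, CC(C)(C)[Si](C)(C)Cl
Why: Standard imidazole-promoted silylation of a phenol.

Step 7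
Reactants: 6 3-allyl-4-(tert-butyldimethylsilyloxy)-2-hydroxybenzoic acid; 9 3-allyl-4-(tert-butyldimethylsilyloxy)benzaldehyde
Product: 11 racemic 8-allyl-2-[3-allyl-4-(tert-butyldimethylsilyloxy)phenyl]-7-(tert-butyldimethylsilyloxy)-4H-1,3-benzodioxin-4-one, via bis(trimethylsilyl) salicylate 10 (not isolated)
Conditions: HMDS (1.2 equiv), CH2Cl2, rt, evaporate; then 9, TMSOTf (10 mol %), CH2Cl2, −78 °C; pyridine quench
Reagents that add atoms: none
Why: Silyl-mediated acetalisation of a hydroxy acid with an aldehyde; TMSOTf activates the aldehyde, the silyl ester and silyl ether oxygens add in turn, and loss of hexamethyldisiloxane drives closure to the cyclic acylal, under aprotic conditions that should spare the aryl TBS ethers and the allyl groups (the acetal centre forms racemic, which does not matter).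

Step 8
Reactants: 11 racemic 8-allyl-2-[3-allyl-4-(tert-butyldimethylsilyloxy)phenyl]-7-(tert-butyldimethylsilyloxy)-4H-1,3-benzodioxin-4-one; 12 2-methyl-2-butene
Product: 13 racemic 7-(tert-butyldimethylsilyloxy)-2-[4-(tert-butyldimethylsilyloxy)-3-prenylphenyl]-8-prenyl-4H-1,3-benzodioxin-4-one
Conditions: second-generation Grubbs catalyst (H2IMes)(PCy3)Cl2Ru=CHPh (5 mol %), 1,4-benzoquinone (10 mol %), 2-methyl-2-butene/CH2Cl2 1:1, 35 °C
Reagents that add atoms: 2-methyl-2-butene (a second equivalent of 12, for the second prenyl group), CC=C(C)C
Why: Olefin cross-metathesis in which each terminal allyl group takes an isopropylidene unit from its own molecule of the excess 2-methyl-2-butene and releases propene; the trisubstituted prenyl alkenes formed should not react further, and benzoquinone suppresses allyl-to-propenyl migration.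

Step 9
Reactants: 13 racemic 7-(tert-butyldimethylsilyloxy)-2-[4-(tert-butyldimethylsilyloxy)-3-prenylphenyl]-8-prenyl-4H-1,3-benzodioxin-4-one
Product: 14 racemic 7-(tert-butyldimethylsilyloxy)-2-[4-(tert-butyldimethylsilyloxy)-3-prenylphenyl]-4-methylene-8-prenyl-4H-1,3-benzodioxine
Conditions: Cp2TiMe2 (3 equiv), toluene, 70 °C, dark; filtration through Et3N-deactivated basic alumina
Reagents that add atoms: dimethyltitanocene, C[Ti](C)(C1C=CC=C1)C1C=CC=C1
Why: Petasis methylenation; thermolysis of Cp2TiMe2 gives Cp2Ti=CH2, whose [2+2] addition to the lactone carbonyl and cycloreversion should deliver the enol ether under neutral conditions without opening the acylal, as established for 1,3-dioxan-4-ones.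

Step 10
Reactants: 14 racemic 7-(tert-butyldimethylsilyloxy)-2-[4-(tert-butyldimethylsilyloxy)-3-prenylphenyl]-4-methylene-8-prenyl-4H-1,3-benzodioxine
Product: 16 (S)-glabrol bis(tert-butyldimethylsilyl) ether, via silyl enol ether aryloxycarbenium ion 15 (not isolated)
Conditions: imidodiphosphorimidate acid built from two like-configured 3,3'-bis[3,5-bis(trifluoromethyl)phenyl]-1,1'-bi-2-naphthol units with both nitrogen substituents SO2CF3 (5 mol %; the antipode that gives the (2S) product), pre-silylated with allyl-TBS (15 mol %), toluene, −60 °C; Et3N quench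
Reagents that add atoms: none
Why: Proposed new method: the silylium ion of the chiral ion pair silylates the enol ether oxygen O3 of 14 and the C2–O3 bond heterolyses to 15, a silyl enol ether tethered through ring A to an aryloxycarbenium ion (O1=C2) that is stabilised by the para-silyloxy ring B and paired with the imidodiphosphorimidate anion; the enol carbon then adds to C2 in a Mukaiyama-type step and the silyl group returns to the anion. The closest known reactions are the Lewis acid Petasis–Ferrier rearrangement of 4-methylene-1,3-dioxanes to tetrahydropyran-4-ones and ion-pair-catalysed additions of enol silanes to oxocarbenium ions. Ring C closes by a 6-endo-trig attack of the enol carbon on the oxocarbenium ion (enol-endo), the only ring size the ortho tether allows. The C2 stereocentre is set by the chiral counteranion, which shields one face of the planar cation (catalyst control), and because ionisation erases the acetal centre both enantiomers of 14 should funnel into the same ion pair. The step needs C–C closure by the enol silane to outrun capture of the cation by the C8 prenyl alkene and recombination at oxygen: the silyl enol ether is by far the strongest π-nucleophile within reach, O-recombination only returns 14, and ionisation at C2–O1 is reversible and unproductive. Pre-silylation of the acid with allyl-TBS removes free protons, so the prenyl groups and the aryl TBS ethers should remain spectators.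

Step 11
Reactants: 16 (S)-glabrol bis(tert-butyldimethylsilyl) ether
Product: 17 glabrol
Conditions: TBAF (2.5 equiv), AcOH (3 equiv), THF, 0 °C; pH 6 phosphate buffer
Reagents that add atoms: none
Why: Fluoride-mediated desilylation of two aryl silyl ethers; acetic acid keeps the medium too weakly basic for the 4'-phenoxide to open ring C to the chalcone, so the C2 configuration should be retained.

Compound list
1 | 2,4-dihydroxybenzoic acid | O=C(O)c1ccc(O)cc1O | starting material
2 | allyl bromide | C=CCBr | starting material
3 | allyl 4-(allyloxy)-2-hydroxybenzoate | C=CCOC(=O)c1ccc(OCC=C)cc1O | intermediate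
4 | allyl 3-allyl-2,4-dihydroxybenzoate | C=CCOC(=O)c1ccc(O)c(CC=C)c1O | intermediate
5 | allyl 3-allyl-4-(tert-butyldimethylsilyloxy)-2-hydroxybenzoate | C=CCOC(=O)c1ccc(O[Si](C)(C)C(C)(C)C)c(CC=C)c1O | intermediate
6 | 3-allyl-4-(tert-butyldimethylsilyloxy)-2-hydroxybenzoic acid | O=C(O)c1ccc(O[Si](C)(C)C(C)(C)C)c(CC=C)c1O | intermediate
7 | 4-(allyloxy)benzaldehyde | C=CCOc1ccc(C=O)cc1 | starting material
8 | 3-allyl-4-hydroxybenzaldehyde | C=CCc1cc(C=O)ccc1O | intermediate
9 | 3-allyl-4-(tert-butyldimethylsilyloxy)benzaldehyde | C=CCc1cc(C=O)ccc1O[Si](C)(C)C(C)(C)C | intermediate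
10 | trimethylsilyl 3-allyl-4-(tert-butyldimethylsilyloxy)-2-(trimethylsilyloxy)benzoate | C=CCc1c(O[Si](C)(C)C)c(C(=O)O[Si](C)(C)C)ccc1O[Si](C)(C)C(C)(C)C | intermediate
11 | racemic 8-allyl-2-[3-allyl-4-(tert-butyldimethylsilyloxy)phenyl]-7-(tert-butyldimethylsilyloxy)-4H-1,3-benzodioxin-4-one | O=C1OC(c2ccc(O[Si](C)(C)C(C)(C)C)c(CC=C)c2)Oc2c1ccc(O[Si](C)(C)C(C)(C)C)c2CC=C | intermediate
12 | 2-methyl-2-butene | CC=C(C)C | starting material
13 | racemic 7-(tert-butyldimethylsilyloxy)-2-[4-(tert-butyldimethylsilyloxy)-3-prenylphenyl]-8-prenyl-4H-1,3-benzodioxin-4-one | O=C1OC(c2ccc(O[Si](C)(C)C(C)(C)C)c(CC=C(C)C)c2)Oc2c1ccc(O[Si](C)(C)C(C)(C)C)c2CC=C(C)C | intermediate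
14 | racemic 7-(tert-butyldimethylsilyloxy)-2-[4-(tert-butyldimethylsilyloxy)-3-prenylphenyl]-4-methylene-8-prenyl-4H-1,3-benzodioxine | C=C1OC(c2ccc(O[Si](C)(C)C(C)(C)C)c(CC=C(C)C)c2)Oc2c1ccc(O[Si](C)(C)C(C)(C)C)c2CC=C(C)C | intermediate
15 | ring-opened cation (imidodiphosphorimidate as counter-ion): TBS enol ether of the ring A aryl methyl ketone whose ortho oxygen carries the 4-(tert-butyldimethylsilyloxy)-3-prenylbenzylidene oxocarbenium unit | C=C(O[Si](C)(C)C(C)(C)C)c1ccc(O[Si](C)(C)C(C)(C)C)c(CC=C(C)C)c1[O+]=Cc1ccc(O[Si](C)(C)C(C)(C)C)c(CC=C(C)C)c1 | intermediate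
16 | (S)-glabrol bis(tert-butyldimethylsilyl) ether, (S)-7-(tert-butyldimethylsilyloxy)-2-[4-(tert-butyldimethylsilyloxy)-3-prenylphenyl]-8-prenylchroman-4-one | CC(C)=CCc1cc([C@@H]2CC(=O)c3ccc(O[Si](C)(C)C(C)(C)C)c(CC=C(C)C)c3O2)ccc1O[Si](C)(C)C(C)(C)C | intermediate
17 | glabrol, (S)-7-hydroxy-2-(4-hydroxy-3-prenylphenyl)-8-prenylchroman-4-one | CC(C)=CCc1cc([C@@H]2CC(=O)c3ccc(O)c(CC=C(C)C)c3O2)ccc1O | target

Total step count: 11. Longest linear sequence: 9 steps (steps 1 to 4 and 7 to 11).

Steps most likely to fail

Step 10. The ion pair may discriminate the two faces of the planar aryloxycarbenium ion poorly, the product may racemise by re-ionisation, or the cation may be intercepted by the C8 prenyl alkene. The fallback sets out from 14 and uses known chemistry only. Mild hydrolysis (PPTS, wet THF, rt) splits the enol acetal into equimolar 1-[4-(tert-butyldimethylsilyloxy)-2-hydroxy-3-prenylphenyl]ethanone F1 and 4-(tert-butyldimethylsilyloxy)-3-prenylbenzaldehyde F2. The crude pair is then joined by a Kabbe condensation (pyrrolidine, toluene, 4 Å molecular sieves, 60 °C; aldol condensation followed by oxa-Michael closure) to racemic glabrol bis(tert-butyldimethylsilyl) ether F3. Preparative chromatography on a polysaccharide carbamate chiral stationary phase separates the (S)-enantiomer from (R)-glabrol bis(tert-butyldimethylsilyl) ether F4. The route is rejoined at 16.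

Step 7. The electron-rich aldehyde may not be captured as the cyclic acylal: the silyl ester may hydrolyse before ring closure, or the product may re-ionise under TMSOTf. The fallback sets out from 9 and 6. The aldehyde is converted into 3-allyl-4-(tert-butyldimethylsilyloxy)benzaldehyde dimethyl acetal F5 (HC(OMe)3, PPTS cat., MeOH, rt). F5 and acid 6 then undergo acid-catalysed acetal exchange (PPTS cat., toluene, 70 °C, 5 Å molecular sieves to remove methanol). The allyl groups tolerate this Brønsted acid better than prenyl groups would. The route is rejoined at 11.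

Step 8. Exchange may stop at one of the two flanked allyl groups, or ruthenium hydride species may move the allyl double bonds into conjugation, giving mixtures that are hard to separate. The fallback sets out from 11. Lemieux–Johnson cleavage (OsO4 cat., NaIO4, 2,6-lutidine, dioxane–water) gives 7-(tert-butyldimethylsilyloxy)-2-[4-(tert-butyldimethylsilyloxy)-3-(2-oxoethyl)phenyl]-8-(2-oxoethyl)-4H-1,3-benzodioxin-4-one F6. A double Wittig olefination with isopropylidenetriphenylphosphorane (from isopropyltriphenylphosphonium iodide and n-BuLi, THF, −78 °C) then builds both prenyl groups. The route is rejoined at 13.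

Further compounds
F1 | step 10 | 1-[4-(tert-butyldimethylsilyloxy)-2-hydroxy-3-prenylphenyl]ethanone | CC(=O)c1ccc(O[Si](C)(C)C(C)(C)C)c(CC=C(C)C)c1O
F2 | step 10 | 4-(tert-butyldimethylsilyloxy)-3-prenylbenzaldehyde | CC(C)=CCc1cc(C=O)ccc1O[Si](C)(C)C(C)(C)C
F3 | step 10 | racemic glabrol bis(tert-butyldimethylsilyl) ether | CC(C)=CCc1cc(C2CC(=O)c3ccc(O[Si](C)(C)C(C)(C)C)c(CC=C(C)C)c3O2)ccc1O[Si](C)(C)C(C)(C)C
F4 | step 10 | (R)-glabrol bis(tert-butyldimethylsilyl) ether | CC(C)=CCc1cc([C@H]2CC(=O)c3ccc(O[Si](C)(C)C(C)(C)C)c(CC=C(C)C)c3O2)ccc1O[Si](C)(C)C(C)(C)C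
F5 | step 7 | 3-allyl-4-(tert-butyldimethylsilyloxy)benzaldehyde dimethyl acetal | COC(OC)c1ccc(O[Si](C)(C)C(C)(C)C)c(CC=C)c1
F6 | step 8 | 7-(tert-butyldimethylsilyloxy)-2-[4-(tert-butyldimethylsilyloxy)-3-(2-oxoethyl)phenyl]-8-(2-oxoethyl)-4H-1,3-benzodioxin-4-one | O=CCc1cc(C2OC(=O)c3ccc(O[Si](C)(C)C(C)(C)C)c(CC=O)c3O2)ccc1O[Si](C)(C)C(C)(C)C
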